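## Structural features

The target has one carbocycle, a cyclohexane (ring A). Its C1 is quaternary and carries the carboxyl carbon C7 and the oxygen O1; C3, C4 and C5 are three contiguous secondary carbinol carbons, and the methylene groups C2 and C6 separate C1 from this triad. O1, O3 and O4 lie on one face of ring A, and O5 and C7 on the other, which is (1R,3R,4S,5R) for the target and the spatial arrangement of (−)-quinic acid. Two (E)-caffeoyl groups esterify the tertiary O1 and the secondary O3 (the hydroxyl cis to O4), while O4, O5 and the acid are free. The fragile parts are the catechols (oxidised in base and air), the cinnamate double bonds (attacked by OsO4, hydrogen and soft nucleophiles) and the two esters, which migrate between O3, O4 and O5 under base. The real difficulty is therefore not the ring but fixing C1 relative to the remote C3–C5 triad, and acylating exactly the two least accessible oxygens while O4, O5 and the acid end up free. The feature used is that C7 and O5 are cis and can both be axial, so C7, C1, C6, C5 and O5 close a γ-lactone (ring B); on this five-membered template ring A is closed at C3=C4 by metathesis of an allyl group on C1 and a vinyl group on C5. The same lactone later masks O5 and the acid, blocks one face of C3=C4 and holds O3 equatorial and O4 axial, which is what tells these two oxygens apart.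

## Logic of the disconnections

**19 ⇒ 18.** No skeletal bond is cut; in the backward sense the C7–O5 ester bond is closed and four phenolic O–acetyl bonds are added. The reason is that the lactone protects O5 and the acid at once and the acetates keep the catechols inert. The gain is that one final operation frees five functions and no separate protecting groups are needed for O5 and C7. The demand is a hydrolysis that cleaves aryl acetates and a strained lactone but leaves two hindered conjugated esters in place, which points to aqueous acid.

**18 ⇒ 17 + 15.** The O3–acyl bond is cut. In the bicyclic chair O3 is equatorial and O4 axial and flanked by the lactone, so the two oxygens of the cis-diol are distinguishable. The gain is that O4 needs no protecting group. The demand is a regioselective acylation that is fast and mild enough to avoid migration of the ester from O3 to O4.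

**17 ⇒ 16 ⇒ 12 + 15.** The O1–acyl bond is cut, and in 16 the two boron–oxygen bonds are restored. O1 is the least reactive oxygen, so its ester is made while it is the only free hydroxyl. The gain is that regiochemistry is not an issue in this acylation. The demand is a forcing acylation that the boron ester survives, followed by a neutral release of the diol.

**15 ⇒ 14 ⇒ 13.** The C–Cl bond and the two O–acetyl bonds are cut. The reason is that an acid chloride is needed for a tertiary alcohol and free phenols would compete. The gain is one acyl donor for both esters. The demand is that the acetates survive acylation and fall in the final acid step.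

**12 ⇒ 11.** The C3–O3 and C4–O4 bonds are cut, together with their link through boron. A cis-diol on the face away from the lactone is the signature of a syn-dihydroxylation of a C3=C4 alkene. The gain is the removal of two stereocentres. The demand is attack anti to the C7–O5 bridge and interception of the very polar triol in a form soluble in organic solvents.

**11 ⇒ 10 (key).** The C3=C4 bond is cut. It is the one ring bond remote from every stereocentre and it is formed by two alkenes that the lactone already holds cis. The gain is a monocyclic lactone with two stereocentres in place of a bridged bicycle. The demand is that allyl and vinyl are cis and that ring closure outruns intermolecular metathesis. O1 is deliberately left free in 10: the catalyst tolerates a tertiary alcohol, and an unsaturated ester on O1 would itself ring-close with the allyl group to a six-membered unsaturated lactone.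

**10 ⇒ 8.** The C1–O1 bond is cut. The electrophile introduced second enters the planar enolate anti to the vinyl group, so carbon must go in first and oxygen second to place allyl cis to vinyl. The gain is that the quaternary centre is reduced to a tertiary one whose configuration is irrelevant. The demand is facial selectivity in the hydroxylation.

**8 ⇒ 5 + 6.** The C1–C2 bond is cut, because a lactone enolate and an allylic halide are a standard pairing. The gain is two small fragments. The demand is mono-alkylation.

**5 ⇒ 4 ⇒ 3 ⇒ 2 ⇒ 1.** The exocyclic C=C bond on the carbon that becomes C4 is cut (olefination), the oxidation level of that carbon is adjusted twice, and the C5–O5 bond is traced to the C–N bond of 1, replaced with retention. The reason is that 1 supplies C5, C6, C1 and C7 with the one stereocentre from which all others are relayed. The gain is a commercial amino acid. The demand is the D-series and handling of 4 without epimerisation.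

## Other disconnections considered

**Alternative 1:** The cut is at C1–C7 and at the O1–acyl bond together.

- Forward key step: the ketone A1 (3-O-caffeoyl, 4,5-O-disiloxane-protected trihydroxycyclohexanone), the acid A2 and the convertible isocyanide A3 combine in a Passerini three-component reaction. The isocyanide carbon adds to the carbonyl, the nitrilium ion is trapped by the carboxylate, and an acyl shift puts the caffeoyl group on O1, giving the α-acyloxy enamide A4; no ring closes.
- In its favour: the tertiary ester, the hardest bond to make by acylation in the chosen route (step 11), arises by an intramolecular acyl transfer, and two bonds and the quaternary centre form in one convergent step. On this point the alternative is the better plan.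
- Against it here: nothing in A1 reliably dictates the face of C1. The isocyanide carbon must end up equatorial, cis to O5; the axial preference of a small linear nucleophile and the syn-axial O3 ester pull in opposite directions, so the outcome cannot be predicted with confidence. Ketones are sluggish Passerini partners, A1 is a β-acyloxy ketone open to E1cB loss of the C3 ester, and the enamide must later be hydrolysed in the presence of three esters and a disiloxane. A1 is most directly made from (−)-quinic acid A5 by excising C7, so the plan removes and rebuilds a carbon and a stereocentre that A5 already has; it is a relay, not a construction of the ring.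
- Comparison: on structure it is equal or better for C3–C5 (bought, not made) and weaker for C1, which the chosen plan ties to C5 through the cis requirement of a ring closure. On mechanism it is an ionic multicomponent reaction against a metal-catalysed ring closure. On step economy it is shorter only if A5 is accepted as the starting point.

**Alternative 2:** The cut runs through C2–C3 and C1–C6.

- Forward key step: the diene A6 and the α-acyloxyacrolein A7, activated as an iminium ion by a chiral primary-amine salt, undergo a [4+2] cycloaddition to A8. C1 then already bears an ester (a phosphonoacetate, which becomes a caffeate by Horner–Wadsworth–Emmons olefination) and the future C7 as a formyl group.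
- In its favour: ring A and the quaternary centre are made in one catalytic enantioselective step from achiral bulk chemicals, which is better step and atom economy for the ring than the seven steps the chosen plan needs to reach 11. The O1 ester is present from the start, so no hindered acylation is needed, and a phosphonoacetate is inert to OsO4; both points are real advantages over the chosen route.
- Against it here: A6 is a gaseous, unactivated diene, and this type of cycloaddition is at its best with more reactive dienes. A8 contains only C1, so C5, C3 and C4 must still be relayed (oxidation of the formyl group, halolactonisation onto C5, elimination, dihydroxylation). After that the plan meets the same bicyclic lactone type and the same O3/O4 problem, and it needs a late double olefination under base next to a free O4 or one more protecting group. Optical purity rests on a catalyst and not on the chiral pool.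
- Comparison: both plans use the lactone as the relay, in opposite directions (C1 to C5 there, C5 to C1 here). The relay by lactonisation is stereospecific and thus better than the facial bias of step 6. The step count to the bicyclic alkene is about equal once the relay steps are counted.

**Alternative 3:** No ring bond is cut; the only bond made at a stereocentre is C1–O1.

- Forward key step: the ketene dithioacetal A10 (C1=C7), which would be derived from shikimic acid A9, is oxidised at an anode. The radical cation is trapped at C1 by the carbonyl oxygen of the O3 tert-butyl carbonate with loss of the tert-butyl group, closing a six-membered cyclic carbonate, and the alcohol A11 adds to C7 to give the orthoester A12.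
- In its favour: all ring carbons and the C3–C5 triad come from A9, and O1 is delivered intramolecularly from O3, so its cis relation to O3 is enforced by geometry. In control of C1 this is better than the chosen plan.
- Against it here: the carbonate ties up exactly the two oxygens, O1 and O3, that must carry the caffeoyl groups. It must be removed again, which returns the plan to acylating a tertiary and an axial secondary hydroxyl. The dithio-orthoester has to be unmasked with thiophilic or oxidising reagents, which is awkward once catechol cinnamates are present. Trapping by a carbonate oxygen to form a quaternary C–O bond is less established than trapping by alcohols, and electrolysis needs dedicated equipment.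
- Comparison: on structure A9 supplies three stereocentres where 1 supplies one, which is better. On mechanism it is radical-cation chemistry against metathesis. On step economy the two are comparable (several steps to A10 and several after A12). The template of the chosen plan, the lactone, protects the right groups (O5 and C7), whereas the carbonate template protects the wrong ones.

Key step: step 7

Remark on the chemistry: locants are those of the target name (C7 is the carboxyl carbon); the acylated secondary oxygen O3 is the one cis to O4, and the template lactone runs from C7 to O5. Checked against this, (3S,5R) for 10 (allyl cis to vinyl, O1 trans) and (1S,5R) for 11 are correct and C5 = R requires the D-amino acid, so no structure needed changing.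

## Route

Step 1
Reactants: 1 D-glutamic acid [(R)-2-aminopentanedioic acid]
Product: 2 (R)-5-oxotetrahydrofuran-2-carboxylic acid
Conditions: NaNO2, aq. HCl, 0 °C → rt
Reagents that add atoms: none
Why: Nitrosative deamination of an α-amino acid; the diazonium group is displaced first by the α-carboxylate and then by the γ-carboxylate, so two inversions give the γ-lactone with net retention and the future C5 is fixed as R.

Step 2
Reactants: 2 (R)-5-oxotetrahydrofuran-2-carboxylic acid
Product: 3 (R)-5-(hydroxymethyl)dihydrofuran-2(3H)-one
Conditions: BH3·SMe2, THF, 0 °C → rt; MeOH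
Reagents that add atoms: none
Why: Chemoselective borane reduction; a free carboxylic acid is reduced through its acyloxyborane much faster than a lactone, and the stereocentre is not involved.

Step 3
Reactants: 3 (R)-5-(hydroxymethyl)dihydrofuran-2(3H)-one
Product: 4 (R)-5-oxotetrahydrofuran-2-carbaldehyde
Conditions: (COCl)2, DMSO, CH2Cl2, −78 °C; Et3N, −78 → 0 °C; non-aqueous work-up, used crude at once
Reagents that add atoms: none
Why: Swern oxidation stops at the aldehyde and runs cold and without water, which suits a water-soluble α-oxygenated aldehyde whose stereocentre can epimerise.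

Step 4
Reactants: 4 (R)-5-oxotetrahydrofuran-2-carbaldehyde
Product: 5 (R)-5-vinyldihydrofuran-2(3H)-one
Conditions: Ph3PCH3Br (1.2 equiv), KN(SiMe3)2 (1.1 equiv), THF, 0 °C; then 4, −78 → 0 °C
Reagents that add atoms: methyltriphenylphosphonium bromide, C[P+](c1ccccc1)(c1ccccc1)c1ccccc1.[Br-]
Why: Wittig methylenation; the preformed ylide, made with a small deficit of base, adds to the aldehyde far faster than to the lactone carbonyl, and addition at low temperature limits enolisation of the α-stereocentre, in line with known olefinations of this aldehyde by non-stabilised ylides.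

Step 5
Reactants: 5 (R)-5-vinyldihydrofuran-2(3H)-one; 6 allyl bromide
Product: 8 (3S,5R)-3-allyl-5-vinyldihydrofuran-2(3H)-one, via lithium enolate 7 (not isolated)
Conditions: LiN(iPr)2 (1.05 equiv), THF, −78 °C; allyl bromide (1.2 equiv), DMPU, −78 → −40 °C
Reagents that add atoms: allyl bromide (6), C=CCBr
Why: Lactone enolate alkylation (SN2 on an allylic bromide); the electrophile should enter mainly anti to the C5 vinyl group, but the configuration at C3 does not matter because this carbon becomes planar again in step 6, so the C3 epimer is carried along.

Step 6
Reactants: 8 (3S,5R)-3-allyl-5-vinyldihydrofuran-2(3H)-one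
Product: 10 (3S,5R)-3-allyl-3-hydroxy-5-vinyldihydrofuran-2(3H)-one, via potassium enolate 9 (not isolated)
Conditions: KN(SiMe3)2 (1.2 equiv), THF, −78 °C; 2-(phenylsulfonyl)-3-phenyloxaziridine (1.5 equiv), −78 °C; AcOH
Reagents that add atoms: 2-(phenylsulfonyl)-3-phenyloxaziridine, O=S(=O)(N1OC1c1ccccc1)c1ccccc1
Why: Davis enolate hydroxylation, in which the enolate carbon attacks the oxaziridine oxygen; the enolate is planar at C3 and the bulky oxidant should approach anti to the C5 vinyl group, which places O1 trans to vinyl and the allyl group cis to it and so sets the quaternary centre C1 of the target. Any C3 epimer formed cannot cyclise in step 7 and is removed there.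

Step 7
Reactants: 10 (3S,5R)-3-allyl-3-hydroxy-5-vinyldihydrofuran-2(3H)-one
Product: 11 (1S,5R)-1-hydroxy-6-oxabicyclo[3.2.1]oct-3-en-7-one
Conditions: second-generation Grubbs catalyst RuCl2(=CHPh)(PCy3)(H2IMes) (5 mol %; H2IMes = 1,3-dimesitylimidazolidin-2-ylidene), CH2Cl2 (5 mM), 40 °C, argon sparge
Reagents that add atoms: none
Why: Olefin metathesis by the Chauvin mechanism: the ruthenium benzylidene exchanges onto the unhindered allyl terminus of 10, the new alkylidene at C3 adds to the C5 vinyl group in an intramolecular [2+2] step, and cycloreversion of the ruthenacyclobutane releases the C3=C4 alkene and a ruthenium methylidene, the two terminal carbons leaving as ethene that the argon stream carries off. The closest known reaction type is the ring-closing metathesis of cis-1,3-dialkenyl five-membered rings, such as cis-2-allyl-5-vinylpyrrolidine carbamates, to bridged bicyclo[3.2.1]octenes. One ring is closed, the six-membered carbocycle C1–C6 (ring A), and it closes as a bridge across the 1,3-positions of the existing γ-lactone (ring B), so that a 6-oxabicyclo[3.2.1]octene results. No stereocentre is created; C1 and C5 pass through unchanged, and only the isomer with allyl and vinyl cis on the lactone can span the ring, so C3-epimeric material left from step 6 stays acyclic and is separated. The selectivity needed is ring closure over intermolecular metathesis; it is secured by high dilution, by the quaternary carbon C1, whose geminal substituents favour the reactive rotamer, and by the low cost of placing two cis substituents pseudo-diaxial on a five-membered ring, and dimers formed through the allyl group can re-enter the cycle because this catalyst equilibrates terminal alkenes. The free tertiary hydroxyl and the lactone are tolerated, and the cis-disubstituted, allylically oxygenated alkene of 11 should be slow to reopen.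

Step 8
Reactants: 11 (1S,5R)-1-hydroxy-6-oxabicyclo[3.2.1]oct-3-en-7-one
Product: 12 3,4-O-(phenylboranediyl)-(−)-quinide [cyclic phenylboronic ester across O3 and O4 of (1S,3R,4R,5R)-1,3,4-trihydroxy-6-oxabicyclo[3.2.1]octan-7-one; O1–H free]
Conditions: OsO4 (2 mol %), N-methylmorpholine N-oxide (1.2 equiv), PhB(OH)2 (1.1 equiv), CH2Cl2, rt
Reagents that add atoms: N-methylmorpholine N-oxide, C[N+]1([O-])CCOCC1 (oxygen source through OsO4, O=[Os](=O)(=O)=O); phenylboronic acid, OB(O)c1ccccc1
Why: Catalytic syn-dihydroxylation ([3+2] addition of OsO4, N-oxide reoxidant) with capture of the osmate ester by the boronic acid, a known anhydrous variant. The C7–O5 bridge spans one face of ring A diaxially, so OsO4 adds to the other face and O3 and O4 arrive cis to each other and anti to the bridge, as in natural quinide. The boronate keeps the very polar triol out of water and masks the diol for step 11.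

Step 9
Reactants: 13 caffeic acid [(E)-3-(3,4-dihydroxyphenyl)acrylic acid]
Product: 14 (E)-3-(3,4-diacetoxyphenyl)acrylic acid
Conditions: Ac2O, pyridine, rt; then H2O, aq. HCl
Reagents that add atoms: acetic anhydride, CC(=O)OC(C)=O
Why: O-Acetylation of the catechol; the mixed anhydride formed at the carboxyl group is hydrolysed on aqueous work-up. Aryl acetates survive the two acylations and are removed by aqueous acid at the end.

Step 10
Reactants: 14 (E)-3-(3,4-diacetoxyphenyl)acrylic acid
Product: 15 (E)-3-(3,4-diacetoxyphenyl)acryloyl chloride
Conditions: (COCl)2, HCONMe2 (cat.), CH2Cl2, 0 °C → rt; evaporation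
Reagents that add atoms: oxalyl chloride, O=C(Cl)C(=O)Cl
Why: Acid chloride formation through the Vilsmeier-type chloroiminium ion; neutral, volatile by-products and no effect on the acetates or the E-alkene.

Step 11
Reactants: 12 3,4-O-(phenylboranediyl)-(−)-quinide; 15 (E)-3-(3,4-diacetoxyphenyl)acryloyl chloride
Product: 16 1-O-[(E)-3-(3,4-diacetoxyphenyl)acryloyl]-3,4-O-(phenylboranediyl)-(−)-quinide
Conditions: 15 (2 equiv), 4-(dimethylamino)pyridine (0.3 equiv), pyridine, CH2Cl2, rt → 40 °C
Reagents that add atoms: (E)-3-(3,4-diacetoxyphenyl)acryloyl chloride (15), CC(=O)Oc1ccc(/C=C/C(=O)Cl)cc1OC(C)=O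
Why: Nucleophile-catalysed acylation through the acylpyridinium ion; O1 is the only free hydroxyl, so the hindered tertiary α-hydroxy lactone can be driven with excess reagent without any question of regiochemistry. This type of acylation is known for O3,O4-protected quinides, and the boronic ester offers no nucleophilic site.

Step 12
Reactants: 16 1-O-[(E)-3-(3,4-diacetoxyphenyl)acryloyl]-3,4-O-(phenylboranediyl)-(−)-quinide
Product: 17 1-O-[(E)-3-(3,4-diacetoxyphenyl)acryloyl]-(−)-quinide (3,4-cis-diol free)
Conditions: propane-1,3-diol (5 equiv), acetone, rt
Reagents that add atoms: none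
Why: Boronic ester exchange (transesterification) to the six-membered boronate of the 1,3-diol, a classical neutral way to remove a phenylboronate; aryl acetates, the cinnamate and the lactone are untouched.

Step 13
Reactants: 17 1-O-[(E)-3-(3,4-diacetoxyphenyl)acryloyl]-(−)-quinide; 15 (E)-3-(3,4-diacetoxyphenyl)acryloyl chloride
Product: 18 1,3-bis-O-[(E)-3-(3,4-diacetoxyphenyl)acryloyl]-(−)-quinide (O4–H free)
Conditions: 15 (1.1 equiv), 2-aminoethyl diphenylborinate Ph2BOCH2CH2NH2 (10 mol %), iPr2NEt (1.5 equiv), MeCN, 0 °C → rt
Reagents that add atoms: (E)-3-(3,4-diacetoxyphenyl)acryloyl chloride (15), CC(=O)Oc1ccc(/C=C/C(=O)Cl)cc1OC(C)=O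
Why: Borinic-acid-catalysed regioselective acylation of a cis-1,2-diol: the diol binds as a tetracoordinate borinate and the equatorial oxygen takes up the acyl chloride. In the quinide chair O3 is equatorial and O4 is axial and flanked by the lactone, so the ester should go to O3. The low temperature and short contact with base limit migration to O4.

Step 14
Reactants: 18 1,3-bis-O-[(E)-3-(3,4-diacetoxyphenyl)acryloyl]-(−)-quinide
Product: 19 1,3-di-O-caffeoylquinic acid [(1R,3R,4S,5R)-1,3-bis{[(E)-3-(3,4-dihydroxyphenyl)acryloyl]oxy}-4,5-dihydroxycyclohexane-1-carboxylic acid]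
Conditions: 2 M aq. HCl/THF (1:2), rt, argon
Reagents that add atoms: water, O
Why: Acid-catalysed ester hydrolysis; aryl acetates and the strained bridged γ-lactone should be cleaved, while the conjugated, hindered caffeoyl esters of a secondary and a tertiary alcohol hydrolyse far more slowly, as in known acid deprotections of acetylated caffeoylquinides. Acid avoids the base-induced acyl migration and catechol oxidation, and acyl–oxygen cleavage of the lactone leaves O5 on C5 with its configuration.

## Compound list

1 | D-glutamic acid, (R)-2-aminopentanedioic acid | N[C@H](CCC(=O)O)C(=O)O | starting material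
2 | (R)-5-oxotetrahydrofuran-2-carboxylic acid | OC(=O)[C@H]1CCC(=O)O1 | intermediate
3 | (R)-5-(hydroxymethyl)dihydrofuran-2(3H)-one | OC[C@H]1CCC(=O)O1 | intermediate
4 | (R)-5-oxotetrahydrofuran-2-carbaldehyde | O=C[C@H]1CCC(=O)O1 | intermediate
5 | (R)-5-vinyldihydrofuran-2(3H)-one | C=C[C@H]1CCC(=O)O1 | intermediate
6 | allyl bromide | C=CCBr | starting material
7 | lithium enolate of 5, lithium (R)-5-vinyl-4,5-dihydrofuran-2-olate (formed in the flask, not isolated) | [Li]OC1=CC[C@H](C=C)O1 | intermediate
8 | (3S,5R)-3-allyl-5-vinyldihydrofuran-2(3H)-one (allyl trans to vinyl; the C3 epimer is equally usable) | C=CC[C@H](C(=O)O1)C[C@@H]1C=C | intermediate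
9 | potassium enolate of 8, potassium (R)-3-allyl-5-vinyl-4,5-dihydrofuran-2-olate (formed in the flask, not isolated) | [K]OC1=C(CC=C)C[C@H](C=C)O1 | intermediate
10 | (3S,5R)-3-allyl-3-hydroxy-5-vinyldihydrofuran-2(3H)-one (allyl cis to vinyl, OH trans) | C=CC[C@@](O)(C(=O)O1)C[C@@H]1C=C | intermediate
11 | (1S,5R)-1-hydroxy-6-oxabicyclo[3.2.1]oct-3-en-7-one | C=2C[C@@](O)(C(=O)O1)C[C@@H]1C=2 | intermediate
12 | 3,4-O-(phenylboranediyl)-(−)-quinide (O3 and O4 cis, anti to the lactone bridge; O1–H free) | c1ccccc1B2O[C@@H]3C[C@@](O)(C(=O)O4)C[C@@H]4[C@@H]3O2 | intermediate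
13 | caffeic acid, (E)-3-(3,4-dihydroxyphenyl)acrylic acid | OC(=O)/C=C/c1ccc(O)c(O)c1 | starting material
14 | (E)-3-(3,4-diacetoxyphenyl)acrylic acid | OC(=O)/C=C/c1ccc(OC(C)=O)c(OC(C)=O)c1 | intermediate
15 | (E)-3-(3,4-diacetoxyphenyl)acryloyl chloride | ClC(=O)/C=C/c1ccc(OC(C)=O)c(OC(C)=O)c1 | intermediate
16 | 1-O-[(E)-3-(3,4-diacetoxyphenyl)acryloyl]-3,4-O-(phenylboranediyl)-(−)-quinide | c1ccccc1B2O[C@@H]3C[C@@](OC(=O)/C=C/c5ccc(OC(C)=O)c(OC(C)=O)c5)(C(=O)O4)C[C@@H]4[C@@H]3O2 | intermediate
17 | 1-O-[(E)-3-(3,4-diacetoxyphenyl)acryloyl]-(−)-quinide (3-OH equatorial and 4-OH axial, both free) | O[C@@H]1C[C@@](OC(=O)/C=C/c3ccc(OC(C)=O)c(OC(C)=O)c3)(C(=O)O2)C[C@@H]2[C@@H]1O | intermediate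
18 | 1,3-bis-O-[(E)-3-(3,4-diacetoxyphenyl)acryloyl]-(−)-quinide (4-OH free) | CC(=O)Oc1ccc(/C=C/C(=O)O[C@@H]2C[C@@](OC(=O)/C=C/c4ccc(OC(C)=O)c(OC(C)=O)c4)(C(=O)O3)C[C@@H]3[C@@H]2O)cc1OC(C)=O | intermediate
19 | 1,3-di-O-caffeoylquinic acid, (1R,3R,4S,5R) | O=C(/C=C/c1ccc(O)c(O)c1)O[C@@H]1C[C@@](OC(=O)/C=C/c2ccc(O)c(O)c2)(C(=O)O)C[C@@H](O)[C@@H]1O | target

## Step count and least certain steps

Total step count: 14. Longest linear sequence: 12 steps (1 to 19 through steps 1–8 and 11–14); steps 9 and 10 are the two-step branch from 13 to 15, which enters at steps 11 and 13.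

**Step 7 (key step).** Intermolecular metathesis through the allyl terminus may outrun ring closure, because closing ring A across the lactone needs both alkenes pseudo-diaxial and creates a strained bridged alkene; slow closure also leaves time for isomerisation of the allyl group by ruthenium hydrides.

Fallback (the order of the two ring closures is reversed; from 10, back at 11): the lactone of 10 is opened with pyrrolidine (neat, rt) to the hydroxy amide (2S,4R)-2-allyl-2,4-dihydroxy-1-(pyrrolidin-1-yl)hex-5-en-1-one F1. This acyclic 1,7-diene is closed with the same ruthenium catalyst to an unstrained cyclohexene, [(1S,5R)-1,5-dihydroxycyclohex-3-en-1-yl](pyrrolidin-1-yl)methanone F2. Because C7 and O5 are cis, F2 is relactonised with camphorsulfonic acid (1.1 equiv, toluene, 60 °C) to 11.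

**Step 6.** Facial discrimination of the enolate may be only moderate, since a vinyl group is a small controller for 1,3-induction, so a sizeable share of material would end as the C3 epimer and be lost at step 7; addition of the enolate to the sulfonylimine by-product is a second loss.

Fallback (the enolate steps are run beside a bulky C5 substituent and the vinyl group is built afterwards; from 3, back at 10):
- 3 is silylated (tert-butyldiphenylsilyl chloride, imidazole, CH2Cl2) to (R)-5-{[(tert-butyldiphenylsilyl)oxy]methyl}dihydrofuran-2(3H)-one F3.
- F3 is allylated (LiN(iPr)2, then 6, THF, −78 °C) to (3S,5R)-3-allyl-5-{[(tert-butyldiphenylsilyl)oxy]methyl}dihydrofuran-2(3H)-one F4.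
- F4 is hydroxylated as in step 6 to (3S,5R)-3-allyl-3-hydroxy-5-{[(tert-butyldiphenylsilyl)oxy]methyl}dihydrofuran-2(3H)-one F5, the large silyloxymethyl group now shielding its face.
- Bu4NF/AcOH in THF gives (3S,5R)-3-allyl-3-hydroxy-5-(hydroxymethyl)dihydrofuran-2(3H)-one F6.
- Swern oxidation gives (2R,4S)-4-allyl-4-hydroxy-5-oxotetrahydrofuran-2-carbaldehyde F7.
- Ph3P=CH2 (2.2 equiv, THF, −78 → 0 °C) gives 10.

This costs two more steps and places the delicate aldehyde later, which is why it is not the first choice.

**Step 11.** Acylation of the hindered tertiary hydroxyl may be slow, and during a long reaction the boronic ester may be lost by exchange with adventitious water or pyridinium chloride, which would expose O3 and O4 to the acid chloride.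

Fallback (the classical ketal in place of the boron ester; from 12, back at 17): exchange of 12 with propane-1,3-diol in acetone gives (−)-quinide F8. 2,2-Dimethoxypropane, p-toluenesulfonic acid (cat.) and acetone give 3,4-O-isopropylidene-(−)-quinide F9. Acylation with 15, 4-(dimethylamino)pyridine and pyridine gives 1-O-[(E)-3-(3,4-diacetoxyphenyl)acryloyl]-3,4-O-isopropylidene-(−)-quinide F10. Aqueous CF3CO2H at 0 °C removes the ketal to give 17.

**Step 13.** Discrimination between O3 and O4 may be insufficient, or the new ester may migrate from O3 to O4 under the basic conditions and a second acylation may follow.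

Fallback (regiochemistry set by orthoester opening instead of by relative reactivity; from 17, back at 19):
- 17 with HC(OMe)3 and camphorsulfonic acid (cat.) in CH2Cl2 gives the cyclic orthoformate 1-O-[(E)-3-(3,4-diacetoxyphenyl)acryloyl]-3,4-O-(methoxymethylene)-(−)-quinide F11 (both epimers at the orthoester carbon).
- 80% aq. AcOH at rt opens it under stereoelectronic control to the axial ester, 1-O-[(E)-3-(3,4-diacetoxyphenyl)acryloyl]-4-O-formyl-(−)-quinide F12, with the equatorial O3–H free.
- 15 and pyridine in CH2Cl2 at 0 °C then give 1,3-bis-O-[(E)-3-(3,4-diacetoxyphenyl)acryloyl]-4-O-formyl-(−)-quinide F13.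
- The conditions of step 14 cleave the formate together with the acetates and the lactone to give 19.

## Further compounds

F1 | step 7 | (2S,4R)-2-allyl-2,4-dihydroxy-1-(pyrrolidin-1-yl)hex-5-en-1-one | C=CC[C@@](O)(C(=O)N1CCCC1)C[C@@H](O)C=C
F2 | step 7 | [(1S,5R)-1,5-dihydroxycyclohex-3-en-1-yl](pyrrolidin-1-yl)methanone | C=2C[C@@](O)(C(=O)N1CCCC1)C[C@@H](O)C=2
F3 | step 6 | (R)-5-{[(tert-butyldiphenylsilyl)oxy]methyl}dihydrofuran-2(3H)-one | CC(C)(C)[Si](c1ccccc1)(c1ccccc1)OC[C@H]1CCC(=O)O1
F4 | step 6 | (3S,5R)-3-allyl-5-{[(tert-butyldiphenylsilyl)oxy]methyl}dihydrofuran-2(3H)-one | C=CC[C@H](C(=O)O1)C[C@@H]1CO[Si](c2ccccc2)(c2ccccc2)C(C)(C)C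
F5 | step 6 | (3S,5R)-3-allyl-3-hydroxy-5-{[(tert-butyldiphenylsilyl)oxy]methyl}dihydrofuran-2(3H)-one | C=CC[C@@](O)(C(=O)O1)C[C@@H]1CO[Si](c2ccccc2)(c2ccccc2)C(C)(C)C
F6 | step 6 | (3S,5R)-3-allyl-3-hydroxy-5-(hydroxymethyl)dihydrofuran-2(3H)-one | C=CC[C@@](O)(C(=O)O1)C[C@@H]1CO
F7 | step 6 | (2R,4S)-4-allyl-4-hydroxy-5-oxotetrahydrofuran-2-carbaldehyde | C=CC[C@@](O)(C(=O)O1)C[C@@H]1C=O
F8 | step 11 | (−)-quinide, (1S,3R,4R,5R)-1,3,4-trihydroxy-6-oxabicyclo[3.2.1]octan-7-one | O[C@@H]1C[C@@](O)(C(=O)O2)C[C@@H]2[C@@H]1O
F9 | step 11 | 3,4-O-isopropylidene-(−)-quinide | CC1(C)O[C@@H]2C[C@@](O)(C(=O)O3)C[C@@H]3[C@@H]2O1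
F10 | step 11 | 1-O-[(E)-3-(3,4-diacetoxyphenyl)acryloyl]-3,4-O-isopropylidene-(−)-quinide | CC1(C)O[C@@H]2C[C@@](OC(=O)/C=C/c4ccc(OC(C)=O)c(OC(C)=O)c4)(C(=O)O3)C[C@@H]3[C@@H]2O1
F11 | step 13 | 1-O-[(E)-3-(3,4-diacetoxyphenyl)acryloyl]-3,4-O-(methoxymethylene)-(−)-quinide (both epimers at the orthoester carbon) | COC1O[C@@H]2C[C@@](OC(=O)/C=C/c4ccc(OC(C)=O)c(OC(C)=O)c4)(C(=O)O3)C[C@@H]3[C@@H]2O1
F12 | step 13 | 1-O-[(E)-3-(3,4-diacetoxyphenyl)acryloyl]-4-O-formyl-(−)-quinide | O[C@@H]1C[C@@](OC(=O)/C=C/c3ccc(OC(C)=O)c(OC(C)=O)c3)(C(=O)O2)C[C@@H]2[C@@H]1OC=O
F13 | step 13 | 1,3-bis-O-[(E)-3-(3,4-diacetoxyphenyl)acryloyl]-4-O-formyl-(−)-quinide | CC(=O)Oc1ccc(/C=C/C(=O)O[C@@H]2C[C@@](OC(=O)/C=C/c4ccc(OC(C)=O)c(OC(C)=O)c4)(C(=O)O3)C[C@@H]3[C@@H]2OC=O)cc1OC(C)=O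
A1 | alternative 1 | 3-O-[(E)-3,4-bis(tert-butyldimethylsilyloxy)cinnamoyl]-4,5-O-(1,1,3,3-tetraisopropyldisiloxane-1,3-diyl) derivative of (3R,5R)-3,4,5-trihydroxycyclohexanone (O3 cis to O4) | O=C(/C=C/c1ccc(O[Si](C)(C)C(C)(C)C)c(O[Si](C)(C)C(C)(C)C)c1)O[C@@H]1CC(=O)C[C@@H](O[Si](C(C)C)(C(C)C)O[Si]2(C(C)C)C(C)C)[C@@H]1O2
A2 | alternative 1 | (E)-3-[3,4-bis(tert-butyldimethylsilyloxy)phenyl]acrylic acid | CC(C)(C)[Si](C)(C)Oc1ccc(/C=C/C(=O)O)cc1O[Si](C)(C)C(C)(C)C
A3 | alternative 1 | 1-isocyanocyclohex-1-ene | [C-]#[N+]C1=CCCCC1
A4 | alternative 1 | N-(cyclohex-1-en-1-yl)amide of 1,3-bis-O-[(E)-3,4-bis(tert-butyldimethylsilyloxy)cinnamoyl]-4,5-O-(1,1,3,3-tetraisopropyldisiloxane-1,3-diyl)quinic acid | O=C(/C=C/c1ccc(O[Si](C)(C)C(C)(C)C)c(O[Si](C)(C)C(C)(C)C)c1)O[C@@H]1C[C@@](OC(=O)/C=C/c3ccc(O[Si](C)(C)C(C)(C)C)c(O[Si](C)(C)C(C)(C)C)c3)(C(=O)NC3=CCCCC3)C[C@@H](O[Si](C(C)C)(C(C)C)O[Si]2(C(C)C)C(C)C)[C@@H]1O2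
A5 | alternative 1 | (−)-quinic acid, (1S,3R,4S,5R)-1,3,4,5-tetrahydroxycyclohexane-1-carboxylic acid | O[C@@H]1C[C@@](O)(C(=O)O)C[C@@H](O)[C@@H]1O
A6 | alternative 2 | buta-1,3-diene | C=CC=C
A7 | alternative 2 | 1-formylvinyl 2-(diethoxyphosphoryl)acetate | C=C(C=O)OC(=O)CP(=O)(OCC)OCC
A8 | alternative 2 | (S)-1-formylcyclohex-3-en-1-yl 2-(diethoxyphosphoryl)acetate | C1C[C@@](OC(=O)CP(=O)(OCC)OCC)(C=O)CC=C1
A9 | alternative 3 | shikimic acid, (3R,4S,5R)-3,4,5-trihydroxycyclohex-1-ene-1-carboxylic acid | O[C@@H]1C=C(C(=O)O)C[C@@H](O)[C@@H]1O
A10 | alternative 3 | 2-cyclohexylidene-1,3-dithiane bearing the C3 tert-butyl carbonate and the 4,5-O-(1,1,3,3-tetraisopropyldisiloxane-1,3-diyl) group, ring configuration as in quinic acid | CC(C)(C)OC(=O)O[C@@H]1CC(=C2SCCCS2)C[C@@H](O[Si](C(C)C)(C(C)C)O[Si]3(C(C)C)C(C)C)[C@@H]1O3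
A11 | alternative 3 | allyl alcohol | C=CCO
A12 | alternative 3 | 1,3-O-carbonyl-4,5-O-(1,1,3,3-tetraisopropyldisiloxane-1,3-diyl)quinic acid masked as its 2-allyloxy-1,3-dithian-2-yl orthoester | O=C1O[C@@H]2C[C@@](O1)(C3(OCC=C)SCCCS3)C[C@@H](O[Si](C(C)C)(C(C)C)O[Si]4(C(C)C)C(C)C)[C@@H]2O4
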